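Locants follow the name (8R)-1,9,13-trimethyl-8-tridecyl-1,5,9,13-tetraazacycloheptadecan-6-one (19). Its only ring, the 17-membered lactam, is closed in the last step.
Key disconnection: N1–C17, with C17 traced back to CO. Ring-closing hydroaminomethylation of the acyclic N13-allyl amino amide 16 makes C16–C17 and N1–C17 in one operation and gives 19 directly.
Enabling feature: the bridge C14–C17 between the N-methyl nitrogens N13 and N1 is a 1,4-diamine, the retron of allylamine + CO + H2 + secondary amine. N9 and N13 are tertiary and N5 is an amide, so N1–H is the only nitrogen that can condense.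
16 comes from ester 14 and N-methylpropane-1,3-diamine (C6–N5). 14 comes from chloride 11 and N-methylallylamine (C12–N13).
C8 and the C8–N9 bond are set by conjugate addition of a homochiral lithium (3-chloropropyl)(1-phenylethyl)amide, which also brings C10–C12, to enoate 3. The auxiliary is then exchanged for the N9 methyl group.

Key step: step 7

Step 1
Reactants: 1 tetradecanal; 2 methyl (triphenylphosphoranylidene)acetate
Product: 3 methyl (E)-hexadec-2-enoate
Conditions: CH2Cl2, rt, 16 h; chromatography to remove any Z isomer
Reagents that add atoms: none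
Why: Wittig olefination with a stabilised ylide, a reagent class that should give mainly the E-enoate the next step needs.

Step 2
Reactants: 4 (R)-1-phenylethylamine; 5 1-bromo-3-chloropropane
Product: 6 (1R)-N-(3-chloropropyl)-1-phenylethan-1-amine
Conditions: 4 (2 equiv), K2CO3, MeCN, 45 °C
Reagents that add atoms: none
Why: Chemoselective SN2 N-alkylation in which the amine should react only at the C–Br end because bromide is the far better leaving group, while the excess of 4 and its α-branch hold back a second alkylation and the benzylic stereocentre is not involved.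

Step 3
Reactants: 3 methyl (E)-hexadec-2-enoate; 6 (1R)-N-(3-chloropropyl)-1-phenylethan-1-amine
Product: 9 methyl (3R)-3-{(3-chloropropyl)[(1R)-1-phenylethyl]amino}hexadecanoate, via lithium amide 7 (not isolated), via lithium enolate 8 (not isolated)
Conditions: 6 (1.6 equiv), n-BuLi (1.55 equiv), THF, −78 °C; then 3, −78 °C, 2 h; sat. aq. NH4Cl
Reagents that add atoms: none
Why: Asymmetric aza-Michael addition of a homochiral lithium N-alkyl-N-(α-methylbenzyl)amide to an E-enoate, in which the (R)-1-phenylethyl group shields one face of the lithium-chelated s-cis enoate so that nitrogen should arrive to give the (3R) centre (the future C8), in the same sense as the N-benzyl and N-allyl congeners, after which enolate 8 is protonated on work-up, and at −78 °C addition should outrun azetidine closure of 7.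

Step 4
Reactants: 9 methyl (3R)-3-{(3-chloropropyl)[(1R)-1-phenylethyl]amino}hexadecanoate
Product: 11 methyl (3R)-3-[(3-chloropropyl)(methyl)amino]hexadecanoate, via secondary amine 10 (not isolated)
Conditions: H2 (5 bar), Pd(OH)2/C, MeOH/AcOH 10:1, rt; then 37% aq. HCHO, H2 (5 bar), rt; NaHCO3 work-up, used at once
Reagents that add atoms: formaldehyde C=O
Why: Hydrogenolysis of the only benzylic C–N bond followed in the same flask by catalytic reductive N-methylation, where acetic acid keeps 10 protonated so that it should not close to an azetidine, unactivated primary alkyl chlorides and esters are inert to Pd/H2 at room temperature, and the non-benzylic C3–N bond keeps its configuration.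

Step 5
Reactants: 11 methyl (3R)-3-[(3-chloropropyl)(methyl)amino]hexadecanoate; 12 N-methylprop-2-en-1-amine (N-methylallylamine)
Product: 14 methyl (3R)-3-(methyl{3-[methyl(prop-2-enyl)amino]propyl}amino)hexadecanoate, via iodide 13 (not isolated)
Conditions: 12 (5 equiv), NaI (0.2 equiv), K2CO3, MeCN, 60 °C, sealed tube
Reagents that add atoms: none
Why: Finkelstein-assisted SN2 amination of a primary halide by an unhindered secondary amine in excess, mild enough that the methyl ester and the β-amino ester stereocentre should survive.

Step 6
Reactants: 14 methyl (3R)-3-(methyl{3-[methyl(prop-2-enyl)amino]propyl}amino)hexadecanoate; 15 N-methylpropane-1,3-diamine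
Product: 16 (3R)-3-(methyl{3-[methyl(prop-2-enyl)amino]propyl}amino)-N-[3-(methylamino)propyl]hexadecanamide
Conditions: 15 (20 equiv), MeOH, rt to 40 °C, 3–5 d; excess 15 distilled off
Reagents that add atoms: none
Why: Uncatalysed aminolysis of a methyl β-(dialkylamino) ester by a large excess of a diamine, the reaction type of the amidation stage of poly(amidoamine) dendrimer growth, in which the primary NH2 is far more reactive toward esters than the NHMe end and the low temperature should hold back retro-aza-Michael cleavage at C3.

Step 7
Reactants: 16 (3R)-3-(methyl{3-[methyl(prop-2-enyl)amino]propyl}amino)-N-[3-(methylamino)propyl]hexadecanamide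
Product: 19 (8R)-1,9,13-trimethyl-8-tridecyl-1,5,9,13-tetraazacycloheptadecan-6-one (target), via amino aldehyde 17 (not isolated), via macrocyclic enamine 18 (not isolated)
Conditions: [Rh(cod)2]BF4 (5 mol %), Xantphos (10 mol %), CO/H2 1:5 (40 bar), toluene/MeOH 1:1, 110 °C; 16 pumped in over 12 h to 2 mM final concentration
Reagents that add atoms: carbon monoxide [C-]#[O+]
Why: Tandem hydroformylation–reductive amination (hydroaminomethylation): the rhodium hydride adds to the terminal C15=C16 alkene of the N13-allyl group, CO inserts and H2 releases the linear amino aldehyde 17, whose new carbonyl carbon is C17, then N1(H)Me condenses with it, losing water, to the macrocyclic enamine 18, which the cationic rhodium hydride hydrogenates to 19. The closest known reaction types are the hydroaminomethylation of tertiary allylamines with secondary amines to 1,4-diamines and the ring-closing hydroaminomethylation used to make polyaza macroheterocycles. The only ring, the 17-membered lactam, is closed by 17-exo-trig attack of N1 on the C17 carbonyl, that is, by forming N1–C17. No stereocentre is created, and C8 lies seven bonds from the nearest reacting atom in a neutral medium, so its configuration should be carried through. The step needs linear regioselectivity, secured by the wide-bite-angle ligand Xantphos and by N13, which can hold only the terminal rhodium alkyl in a five-membered chelate, and it needs nitrogen selectivity, which is built in because N9 and N13 are tertiary (no pyrrolidine sink) and N5 is an amide, leaving N1 as the only amine N–H. Ring closure versus oligomerisation is handled by slow addition at high dilution and by the reversibility of the condensation, which lets open-chain oligomers revert before the slower, irreversible hydrogenation.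

Compound list
1 | tetradecanal | CCCCCCCCCCCCCC=O | starting material
2 | methyl (triphenylphosphoranylidene)acetate | COC(=O)C=P(c1ccccc1)(c1ccccc1)c1ccccc1 | starting material
3 | methyl (E)-hexadec-2-enoate | CCCCCCCCCCCCC/C=C/C(=O)OC | intermediate
4 | (R)-1-phenylethylamine | C[C@@H](N)c1ccccc1 | starting material
5 | 1-bromo-3-chloropropane | ClCCCBr | starting material
6 | (1R)-N-(3-chloropropyl)-1-phenylethan-1-amine | C[C@@H](NCCCCl)c1ccccc1 | intermediate
7 | lithium (R)-(3-chloropropyl)(1-phenylethyl)amide | C[C@@H]([N-]CCCCl)c1ccccc1.[Li+] | intermediate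
8 | lithium enolate of 9 (enolate oxygen cis to C3) | CCCCCCCCCCCCC[C@H](/C=C(\[O-])OC)N(CCCCl)[C@H](C)c1ccccc1.[Li+] | intermediate
9 | methyl (3R)-3-{(3-chloropropyl)[(1R)-1-phenylethyl]amino}hexadecanoate | CCCCCCCCCCCCC[C@H](CC(=O)OC)N(CCCCl)[C@H](C)c1ccccc1 | intermediate
10 | methyl (3R)-3-[(3-chloropropyl)amino]hexadecanoate | CCCCCCCCCCCCC[C@H](CC(=O)OC)NCCCCl | intermediate
11 | methyl (3R)-3-[(3-chloropropyl)(methyl)amino]hexadecanoate | CCCCCCCCCCCCC[C@H](CC(=O)OC)N(C)CCCCl | intermediate
12 | N-methylprop-2-en-1-amine | CNCC=C | starting material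
13 | methyl (3R)-3-[(3-iodopropyl)(methyl)amino]hexadecanoate | CCCCCCCCCCCCC[C@H](CC(=O)OC)N(C)CCCI | intermediate
14 | methyl (3R)-3-(methyl{3-[methyl(prop-2-enyl)amino]propyl}amino)hexadecanoate | CCCCCCCCCCCCC[C@H](CC(=O)OC)N(C)CCCN(C)CC=C | intermediate
15 | N-methylpropane-1,3-diamine | CNCCCN | starting material
16 | (3R)-3-(methyl{3-[methyl(prop-2-enyl)amino]propyl}amino)-N-[3-(methylamino)propyl]hexadecanamide | CCCCCCCCCCCCC[C@H](CC(=O)NCCCNC)N(C)CCCN(C)CC=C | intermediate
17 | (3R)-3-(methyl{3-[methyl(4-oxobutyl)amino]propyl}amino)-N-[3-(methylamino)propyl]hexadecanamide | CCCCCCCCCCCCC[C@H](CC(=O)NCCCNC)N(C)CCCN(C)CCCC=O | intermediate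
18 | (8R,16E)-1,9,13-trimethyl-8-tridecyl-1,5,9,13-tetraazacycloheptadec-16-en-6-one | CCCCCCCCCCCCC[C@@H]1CC(=O)NCCCN(C)/C=C/CCN(C)CCCN1C | intermediate
19 | (8R)-1,9,13-trimethyl-8-tridecyl-1,5,9,13-tetraazacycloheptadecan-6-one | CCCCCCCCCCCCC[C@@H]1CC(=O)NCCCN(C)CCCCN(C)CCCN1C | target

Total steps: 7. Longest linear sequence: 6 (steps 1, 3, 4, 5, 6, 7).

Steps most likely to fail

Step 7. The allyl double bond may migrate toward N13. Hydroformylation may go branched, or the alkene may simply be hydrogenated. Intermolecular condensation may outrun ring closure. In the fallback, C17 is bought in as a masked aldehyde and the ring is closed by hydride reductive amination. It sets out from 11, which is aminated with commercial 4,4-diethoxy-N-methylbutan-1-amine (NaI, K2CO3, MeCN, 60 °C) to give methyl (3R)-3-({3-[(4,4-diethoxybutyl)(methyl)amino]propyl}(methyl)amino)hexadecanoate F1. Aminolysis with 15 as in step 6 should give (3R)-3-({3-[(4,4-diethoxybutyl)(methyl)amino]propyl}(methyl)amino)-N-[3-(methylamino)propyl]hexadecanamide F2. Aqueous HCl unmasks the aldehyde and the fallback comes back to the route at 17 (as its salt). Slow addition of 17 to NaBH(OAc)3 in CH2Cl2/AcOH at high dilution then closes N1–C17 and should give 19.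

Step 3. Lithium amide 7 may alkylate itself to an azetidine before it adds, or facial selectivity may erode with the chloropropyl substituent. In the fallback, the chloride is installed only after the C–N bond is made. It sets out from 3, which takes up the lithium amide of commercial (R)-N-allyl-1-phenylethylamine (n-BuLi, THF, −78 °C) to give methyl (3R)-3-{prop-2-enyl[(1R)-1-phenylethyl]amino}hexadecanoate F3. Hydroboration with 9-BBN (THF, rt) should give methyl (3R)-3-{[3-(9-borabicyclo[3.3.1]nonan-9-yl)propyl][(1R)-1-phenylethyl]amino}hexadecanoate F4. This is oxidised in the same flask (NaBO3·4H2O, THF/H2O) to methyl (3R)-3-{(3-hydroxypropyl)[(1R)-1-phenylethyl]amino}hexadecanoate F5. SOCl2 in CH2Cl2 converts F5 into 9, where the fallback rejoins the route.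

Step 6. Aminolysis may be sluggish. If it is forced by heating, retro-aza-Michael loss of the amine may follow, with erosion of the C3 configuration. In the fallback, an activated acid is coupled with a masked diamine. It sets out from 14, which is saponified (LiOH, THF/H2O, rt, then neutralisation) to (3R)-3-(methyl{3-[methyl(prop-2-enyl)amino]propyl}amino)hexadecanoic acid F6. Coupling with commercial tert-butyl (3-aminopropyl)(methyl)carbamate (DCC, catalytic HOBt, CH2Cl2) should give tert-butyl methyl{3-[(3R)-3-(methyl{3-[methyl(prop-2-enyl)amino]propyl}amino)hexadecanamido]propyl}carbamate F7. TFA/CH2Cl2 followed by a basic work-up returns to the route at 16.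

Further compounds
F1 | step 7 | methyl (3R)-3-({3-[(4,4-diethoxybutyl)(methyl)amino]propyl}(methyl)amino)hexadecanoate | CCCCCCCCCCCCC[C@H](CC(=O)OC)N(C)CCCN(C)CCCC(OCC)OCC
F2 | step 7 | (3R)-3-({3-[(4,4-diethoxybutyl)(methyl)amino]propyl}(methyl)amino)-N-[3-(methylamino)propyl]hexadecanamide | CCCCCCCCCCCCC[C@H](CC(=O)NCCCNC)N(C)CCCN(C)CCCC(OCC)OCC
F3 | step 3 | methyl (3R)-3-{prop-2-enyl[(1R)-1-phenylethyl]amino}hexadecanoate | CCCCCCCCCCCCC[C@H](CC(=O)OC)N(CC=C)[C@H](C)c1ccccc1
F4 | step 3 | methyl (3R)-3-{[3-(9-borabicyclo[3.3.1]nonan-9-yl)propyl][(1R)-1-phenylethyl]amino}hexadecanoate | CCCCCCCCCCCCC[C@H](CC(=O)OC)N(CCCB1C2CCCC1CCC2)[C@H](C)c1ccccc1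
F5 | step 3 | methyl (3R)-3-{(3-hydroxypropyl)[(1R)-1-phenylethyl]amino}hexadecanoate | CCCCCCCCCCCCC[C@H](CC(=O)OC)N(CCCO)[C@H](C)c1ccccc1
F6 | step 6 | (3R)-3-(methyl{3-[methyl(prop-2-enyl)amino]propyl}amino)hexadecanoic acid | CCCCCCCCCCCCC[C@H](CC(=O)O)N(C)CCCN(C)CC=C
F7 | step 6 | tert-butyl methyl{3-[(3R)-3-(methyl{3-[methyl(prop-2-enyl)amino]propyl}amino)hexadecanamido]propyl}carbamate | CCCCCCCCCCCCC[C@H](CC(=O)NCCCN(C)C(=O)OC(C)(C)C)N(C)CCCN(C)CC=C
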